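The ten-membered carbocycle (germacrane C1–C10) is closed last, by a four-atom ring expansion. Two features are exploited. The oxirane is cis-fused (C3 and C6 lie on the same side of C4–C5), so C1–C6 can be folded back into a cyclohexene oxide. O-6 also sits 1,5 to the C1=C10 alkene, which is the retron of an anionic oxy-Cope rearrangement. The precursor is a chiral-pool 7-oxabicyclo[4.1.0]heptan-2-ol bearing trans isopropenyl (C1) and (E)-2-alkoxyalkenyl (C6) groups. One operation forms C8–C9, breaks C1–C6 and delivers the ring, the E-alkene, C8 and, after in-flask equilibration, C7, with the epoxide untouched.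

Key step: step 9

Remark on numbering: germacrane numbering is used throughout. C1(H)=C10(CH3), C2H2, C3H2, C4(CH3)–O–C5(H) oxirane, C6 (OAc), C7 (i-Pr), C8 (OBz), C9H2.

Assumption: alcohol 1 is bought as the (1S,4R) isomer. Only its C4 centre matters, because C1 becomes sp2 in step 1.

Step 1
Reactants: 1 (1S,4R)-p-mentha-2,8-dien-1-ol
Product: 2 (S)-isopiperitenone
Conditions: PCC, powdered 4 Å MS, CH2Cl2, rt
Reagents that add atoms: pyridinium chlorochromate, [O-][Cr](=O)(=O)Cl.c1cc[nH+]cc1
Why: Babler–Dauben oxidative 1,3-transposition, in which the tertiary allylic chromate ester undergoes a [3,3] shift and is oxidised to the β-methyl enone, while the isopropenyl-bearing centre (later C1) is untouched under non-basic conditions.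

Step 2
Reactants: 2 (S)-isopiperitenone
Product: 3 (1S,6S)-cis-isopiperitenol
Conditions: L-Selectride, THF, −78 °C; H2O
Reagents that add atoms: none
Why: 1,2-reduction of a β,β-disubstituted enone by a bulky trialkylborohydride, in which hydride approaches opposite the neighbouring isopropenyl group and so sets the pseudo-axial carbinol cis to it.

Step 3
Reactants: 3 (1S,6S)-cis-isopiperitenol
Product: 4 all-cis epoxy alcohol
Conditions: VO(acac)2 (cat.), t-BuOOH, toluene, 0 °C
Reagents that add atoms: tert-butyl hydroperoxide, CC(C)(C)OO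
Why: Hydroxyl-directed vanadium-catalysed epoxidation, in which the vanadate ester delivers oxygen to the allylic ring alkene on the OH face, setting C4 and C5 cis to OH and isopropenyl and sparing the 1,1-disubstituted alkene.

Step 4
Reactants: 4 all-cis epoxy alcohol
Product: 5 cis-isopiperitenone oxide
Conditions: Dess–Martin periodinane, pyridine, CH2Cl2, 0 °C
Reagents that add atoms: none
Why: Dess–Martin oxidation is essentially neutral, so the doubly activated, epimerisable α-centre and the oxirane should survive.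

Step 5
Reactants: 6 4-methoxybenzyl alcohol; 7 3-methylbutanoyl chloride
Product: 8 4-methoxybenzyl 3-methylbutanoate
Conditions: Et3N, DMAP (cat.), CH2Cl2, 0 °C
Reagents that add atoms: none
Why: DMAP-catalysed acylation of a primary alcohol by an acid chloride.

Step 6
Reactants: 8 4-methoxybenzyl 3-methylbutanoate
Product: 10 4-methoxybenzyl 3-methylbut-1-ynyl ether, via ketene acetal phosphate 9 (not isolated)
Conditions: LDA, THF, −78 °C; ClP(O)(OEt)2; then t-BuLi, −78 °C
Reagents that add atoms: none
Why: O-phosphorylation of the ester enolate followed by base-induced β-elimination of phosphate (enol phosphate to alkyne elimination) gives the 1-alkoxyalkyne, which is kept cold because benzyl alkynyl ethers rearrange on heating.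

Step 7
Reactants: 10 4-methoxybenzyl 3-methylbut-1-ynyl ether
Product: 12 (E)-2-iodo-1-(4-methoxybenzyloxy)-3-methylbut-1-ene, via alkenylzirconocene 11 (not isolated)
Conditions: Cp2Zr(H)Cl, THF, 0 °C to rt; then I2 (1 equiv), −78 °C
Reagents that add atoms: iodine, II
Why: Syn hydrozirconation of the polarised ynol ether puts hydride on the oxygen-bearing carbon and Zr on the β-carbon, and iodinolysis with retention gives the alkene with I trans to OPMB.

Step 8
Reactants: 12 (E)-2-iodo-1-(4-methoxybenzyloxy)-3-methylbut-1-ene; 5 cis-isopiperitenone oxide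
Product: 14 trans-dialkenyl epoxy carbinol, via alkenyllithium 13 (not isolated)
Conditions: 12, t-BuLi (2 equiv), Et2O, −90 °C; then 5, −78 °C; H2O; Et3N-deactivated SiO2
Reagents that add atoms: none
Why: Iodine–lithium exchange with retention gives a trans-2-alkoxyvinyllithium (usable only at or below −78 °C), and its 1,2-addition occurs opposite both the oxirane oxygen (Felkin–Anh) and the isopropenyl group, setting C6 with OH syn to the oxirane and the two alkenyl groups trans.

Step 9
Reactants: 14 trans-dialkenyl epoxy carbinol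
Product: 18 (4S,5S,7R,8S)-4,5-epoxy-8-(4-methoxybenzyloxy)germacr-1(10)E-en-6-one, via potassium alkoxide 15 (not isolated), via potassium enolate 16 (not isolated), via 7-epi ketone 17 (not isolated)
Conditions: KH, 18-crown-6, THF, 0 to 35 °C; then H2O (few equiv) in THF, 0 °C; pH 7 buffer
Reagents that add atoms: none
Why: KH/18-crown-6 gives the naked tertiary alkoxide 15, in which the array C8=C7–C6–C1–C10=C9 undergoes a concerted [3,3] shift that is irreversible because enolate 16 is formed; this is the anionic oxy-Cope rearrangement, the known four-atom ring expansion of trans-1,2-dialkenylcyclohexanols to (E)-cyclodec-5-enones. The ten-membered ring is closed by C8–C9 bond formation between the two alkene termini while the C1–C6 bond of the six-membered ring breaks, so the cis-fused oxirane is carried over unchanged as the C4–C5 cis-epoxide. The alkenyl groups are trans-diequatorial, which admits only the chair transition state with C2 and C5 equatorial; this makes C1=C10 E, and because the E enol ether holds OPMB equatorial, suprafacial bonding at the C8 face dictated by C1/C6 gives 8S (chirality transfer from C1, which is destroyed). C7 is set after the shift: peripheral protonation of 16 should give mainly 17, whose isopropyl group points across the ring, and the KOH–crown released by the water quench re-enolises it until both epimers are funnelled into 18, in which i-Pr and OPMB are trans-diequatorial on the crown conformer. The step needs no Payne migration, which is secured because O-6 is syn to the oxirane oxygen and cannot reach the back side of C5–O. It also needs no E1cB loss of PMBO−, which is disfavoured because the C8–O bond lies in the nodal plane of the enolate (the new C8–C9 bond is the one aligned with the π system) and the ring resists the rotation required.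

Step 10
Reactants: 18 (4S,5S,7R,8S)-4,5-epoxy-8-(4-methoxybenzyloxy)germacr-1(10)E-en-6-one
Product: 19 (4S,5R,6R,7S,8S)-4,5-epoxy-8-(4-methoxybenzyloxy)germacr-1(10)E-en-6-ol
Conditions: NaBH4, CeCl3·7H2O, MeOH, −78 °C
Reagents that add atoms: none
Why: Luche reduction, in which Ce(III) chelation between the carbonyl and oxirane oxygens (erythro-selective reduction of α,β-epoxy ketones) and peripheral hydride attack on the crown conformer both predict the 6R alcohol.

Step 11
Reactants: 19 (4S,5R,6R,7S,8S)-4,5-epoxy-8-(4-methoxybenzyloxy)germacr-1(10)E-en-6-ol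
Product: 20 6-acetate 8-PMB ether
Conditions: Ac2O, DMAP (cat.), pyridine, rt
Reagents that add atoms: acetic anhydride, CC(=O)OC(C)=O
Why: DMAP-catalysed acetylation under basic conditions touches neither the epoxide, the alkene nor any stereocentre.

Step 12
Reactants: 20 6-acetate 8-PMB ether
Product: 21 6-acetate 8-alcohol
Conditions: DDQ, CH2Cl2/pH 7 buffer, 0 °C
Reagents that add atoms: none
Why: Oxidative PMB ether cleavage (benzylic hydride abstraction by DDQ, then hydrolysis of the oxocarbenium ion), buffered so that the acid-labile epoxy-alkene pair does not cyclise transannularly.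

Step 13
Reactants: 21 6-acetate 8-alcohol
Product: 22 target CNP0112246.1
Conditions: BzCl, DMAP (cat.), pyridine, 0 °C to rt
Reagents that add atoms: benzoyl chloride, O=C(Cl)c1ccccc1
Why: DMAP-catalysed benzoylation of the remaining secondary alcohol proceeds with retention at C8, and is run cold and short to avoid 1,3-acetyl migration.

Compound list
1 | (1S,4R)-1-methyl-4-(prop-1-en-2-yl)cyclohex-2-en-1-ol (p-mentha-2,8-dien-1-ol) | O[C@]1(C)C=C[C@H](C(C)=C)CC1 | starting material
2 | (6S)-3-methyl-6-(prop-1-en-2-yl)cyclohex-2-en-1-one ((S)-isopiperitenone) | O=C1[C@H](C(C)=C)CCC(C)=C1 | intermediate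
3 | (1S,6S)-3-methyl-6-(prop-1-en-2-yl)cyclohex-2-en-1-ol (OH cis to isopropenyl) | O[C@@H]1[C@H](C(C)=C)CCC(C)=C1 | intermediate
4 | (1R,2R,3S,6S)-6-methyl-3-(prop-1-en-2-yl)-7-oxabicyclo[4.1.0]heptan-2-ol (OH, oxirane O and isopropenyl on one face) | O[C@@H]1[C@H](C(C)=C)CC[C@]2(C)O[C@H]12 | intermediate
5 | (1S,3S,6S)-6-methyl-3-(prop-1-en-2-yl)-7-oxabicyclo[4.1.0]heptan-2-one (oxirane O cis to isopropenyl) | O=C1[C@H](C(C)=C)CC[C@]2(C)O[C@H]12 | intermediate
6 | 4-methoxybenzyl alcohol | COc1ccc(CO)cc1 | starting material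
7 | 3-methylbutanoyl chloride | CC(C)CC(=O)Cl | starting material
8 | 4-methoxybenzyl 3-methylbutanoate | CC(C)CC(=O)OCc1ccc(OC)cc1 | intermediate
9 | diethyl 1-(4-methoxybenzyloxy)-3-methylbut-1-enyl phosphate (E/Z irrelevant, not defined) | CC(C)C=C(OCc1ccc(OC)cc1)OP(=O)(OCC)OCC | intermediate
10 | 1-methoxy-4-{[(3-methylbut-1-yn-1-yl)oxy]methyl}benzene | CC(C)C#COCc1ccc(OC)cc1 | intermediate
11 | chloro[(E)-1-(4-methoxybenzyloxy)-3-methylbut-1-en-2-yl]zirconocene (Zr trans to OPMB; Cp drawn η1) | CC(C)/C(=C\OCc1ccc(OC)cc1)[Zr](Cl)(C1C=CC=C1)C1C=CC=C1 | intermediate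
12 | (E)-2-iodo-1-(4-methoxybenzyloxy)-3-methylbut-1-ene (I trans to OPMB) | CC(C)/C(I)=C\OCc1ccc(OC)cc1 | intermediate
13 | (Z)-1-(4-methoxybenzyloxy)-3-methylbut-1-en-2-yllithium (Li trans to OPMB) | [Li]/C(C(C)C)=C/OCc1ccc(OC)cc1 | intermediate
14 | (1R,2S,3S,6S)-2-[(1E)-1-(4-methoxybenzyloxy)-3-methylbut-1-en-2-yl]-6-methyl-3-(prop-1-en-2-yl)-7-oxabicyclo[4.1.0]heptan-2-ol | O[C@]1(/C(C(C)C)=C/OCc3ccc(OC)cc3)[C@H](C(C)=C)CC[C@]2(C)O[C@H]12 | intermediate
15 | potassium alkoxide of 14 | [K+].[O-][C@]1(/C(C(C)C)=C/OCc3ccc(OC)cc3)[C@H](C(C)=C)CC[C@]2(C)O[C@H]12 | intermediate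
16 | potassium C6=C7 enolate of 18 (O− cis to C8, C5 trans to C8) | [K+].[O-]/C1=C(/C(C)C)[C@@H](OCc3ccc(OC)cc3)C/C(C)=C/CC[C@]2(C)O[C@H]12 | intermediate
17 | (4S,5S,7S,8S)-4,5-epoxy-8-(4-methoxybenzyloxy)germacr-1(10)E-en-6-one (7-epimer of 18) | O=C1[C@@H](C(C)C)[C@@H](OCc3ccc(OC)cc3)C/C(C)=C/CC[C@]2(C)O[C@H]12 | intermediate
18 | (4S,5S,7R,8S)-4,5-epoxy-8-(4-methoxybenzyloxy)germacr-1(10)E-en-6-one | O=C1[C@H](C(C)C)[C@@H](OCc3ccc(OC)cc3)C/C(C)=C/CC[C@]2(C)O[C@H]12 | intermediate
19 | (4S,5R,6R,7S,8S)-4,5-epoxy-8-(4-methoxybenzyloxy)germacr-1(10)E-en-6-ol | O[C@@H]1[C@H](C(C)C)[C@@H](OCc3ccc(OC)cc3)C/C(C)=C/CC[C@]2(C)O[C@H]12 | intermediate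
20 | (4S,5R,6R,7R,8S)-4,5-epoxy-8-(4-methoxybenzyloxy)germacr-1(10)E-en-6-yl acetate | CC(=O)O[C@@H]1[C@H](C(C)C)[C@@H](OCc3ccc(OC)cc3)C/C(C)=C/CC[C@]2(C)O[C@H]12 | intermediate
21 | (4S,5R,6R,7R,8S)-4,5-epoxy-8-hydroxygermacr-1(10)E-en-6-yl acetate | CC(=O)O[C@@H]1[C@H](C(C)C)[C@@H](O)C/C(C)=C/CC[C@]2(C)O[C@H]12 | intermediate
22 | (4S,5R,6R,7R,8S)-6-acetoxy-4,5-epoxygermacr-1(10)E-en-8-yl benzoate (CNP0112246.1) | CC(=O)O[C@@H]1[C@H](C(C)C)[C@@H](OC(=O)c2ccccc2)C/C(C)=C/CC[C@]2(C)O[C@H]12 | target

Total step count: 13. Longest linear sequence: 10 steps (steps 1–4 and 8–13). The side chain (steps 5–7) is made in parallel.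

Steps most likely to fail

1. **Step 9.** The enolate may lose the C8 alkoxide by E1cB during the rearrangement or the equilibration. The C7 equilibrium may also not lie far enough on the side of 18. The fallback runs from 5 back to 18 and introduces O-8 after the ring expansion instead of carrying it through.
   - 3-Methylbut-1-en-2-yllithium (from commercial 2-bromo-3-methylbut-1-ene) is added to 5 to give the 2-(3-methylbut-1-en-2-yl) epoxy carbinol F1.
   - Its anionic oxy-Cope rearrangement, now free of any β-leaving group, is quenched with Me3SiCl to give the ring-expanded trimethylsilyl enol ether F2.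
   - Saegusa–Ito dehydrogenation with Pd(OAc)2 gives the cross-conjugated (7Z)-enone F3.
   - Copper-catalysed conjugate borylation (B2pin2, CuCl, NaOt-Bu, MeOH) from the periphery gives the β-boryl ketone F4.
   - Oxidation with NaBO3, with retention, gives the β-hydroxy ketone F5.
   - Neutral PMB transfer (2-(4-methoxybenzyloxy)-4-methylquinoline, MeOTf, MgO) returns to 18.

2. **Step 7.** Regiocontrol of the hydrozirconation may be lost, with the bulky isopropyl group pushing zirconium onto the oxygen-bearing carbon. The ynol ether may also decay before it reacts. The fallback runs from 6 back to 13 and takes the E geometry from an anti addition instead of a syn hydrometalation.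
   - 3-Methylbut-1-yne is treated with IBr to give (E)-2-bromo-1-iodo-3-methylbut-1-ene F6.
   - Copper-catalysed vinylation of 6 at the C–I bond (CuI, tetramethylphenanthroline, Cs2CO3), with retention, gives (E)-2-bromo-1-(4-methoxybenzyloxy)-3-methylbut-1-ene F7.
   - Bromine–lithium exchange at −78 °C gives 13.

3. **Step 10.** Facial selectivity may be poor if the ketone reacts through a conformer other than the crown or without chelation.

Further compounds
F1 | step 9 | (1R,2S,3S,6S)-6-methyl-2-(3-methylbut-1-en-2-yl)-3-(prop-1-en-2-yl)-7-oxabicyclo[4.1.0]heptan-2-ol | O[C@]1(C(=C)C(C)C)[C@H](C(C)=C)CC[C@]2(C)O[C@H]12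
F2 | step 9 | (4S,5S)-4,5-epoxy-6-(trimethylsilyloxy)germacra-1(10)E,6-diene (OSi cis to C8) | C[Si](C)(C)O/C1=C(/C(C)C)CC/C(C)=C/CC[C@]2(C)O[C@H]12
F3 | step 9 | (4S,5S)-4,5-epoxygermacra-1(10)E,7Z-dien-6-one | O=C1/C(C(C)C)=C\C/C(C)=C/CC[C@]2(C)O[C@H]12
F4 | step 9 | (4S,5S,7S,8S)-4,5-epoxy-8-(pinacolatoboryl)germacr-1(10)E-en-6-one | O=C1[C@H](C(C)C)[C@@H](B3OC(C)(C)C(C)(C)O3)C/C(C)=C/CC[C@]2(C)O[C@H]12
F5 | step 9 | (4S,5S,7R,8S)-4,5-epoxy-8-hydroxygermacr-1(10)E-en-6-one | O=C1[C@H](C(C)C)[C@@H](O)C/C(C)=C/CC[C@]2(C)O[C@H]12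
F6 | step 7 | (E)-2-bromo-1-iodo-3-methylbut-1-ene | I/C=C(/Br)C(C)C
F7 | step 7 | (E)-2-bromo-1-(4-methoxybenzyloxy)-3-methylbut-1-ene | Br/C(C(C)C)=C/OCc1ccc(OC)cc1
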